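The 1,2-dioxane ring (O1, O2, C3–C6) is cut by a retro-oxa-Michael disconnection: C3 carries the CH2CO2H arm, so its ring oxygen O2 lies β to the carboxyl carbon. The key step closes the dioxane by 6-exo-trig addition of a C6 hydroperoxide to an (E)-enoate, forming O2–C3 and setting C3 trans (diequatorial) to C6 in one operation. Its precursor is an open-chain hydroperoxy enoate on a trans-2,5-disubstituted oxolane. That compound comes from a glutamic-acid-derived lactone (oxolane C5'), a Z-selective Wittig reaction, a hydroxyl-directed rhenium oxidative cyclisation (oxolane ring, C2' and the C6 carbinol) and an invertive triflate displacement by H2O2.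

Key step: step 14

Remark on the chemistry: the SMILES is read as the (3S,6S)-1,2-dioxane bearing a (2S,5R)-oxolane (3,6-trans dioxane, 2,5-trans oxolane, threo across C6–C2'); C2' is the oxolane carbon bonded to C6 and C5' carries the C14 chain.

**Step 1**
Reactants: 1 hept-6-yn-1-ol
Product: 2 7-bromohept-6-yn-1-ol
Conditions: NBS, AgNO3 (10 mol %), acetone, rt
Reagents that add atoms: N-bromosuccinimide, O=C1CCC(=O)N1Br
Why: Silver-catalysed electrophilic bromination of the terminal alkyne (through the silver acetylide) should give the 1-bromoalkyne needed for the diyne coupling and leave the primary alcohol untouched.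

**Step 2**
Reactants: 2 7-bromohept-6-yn-1-ol; 3 hex-1-en-5-yne
Product: 4 tridec-12-ene-6,8-diyn-1-ol
Conditions: CuCl (5 mol %), NH2OH·HCl, 30% aq. n-BuNH2, Et2O, 0 °C → rt
Reagents that add atoms: none
Why: Cadiot–Chodkiewicz coupling of the copper acetylide of 3 with bromoalkyne 2 should give the unsymmetrical 1,3-diyne, hydroxylamine keeping the copper monovalent so that oxidative homocoupling is suppressed.

**Step 3**
Reactants: 4 tridec-12-ene-6,8-diyn-1-ol
Product: 5 (6Z,8Z)-trideca-6,8,12-trien-1-ol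
Conditions: Zn dust activated with Cu(OAc)2 and AgNO3, MeOH/H2O 1:1, rt → 40 °C
Reagents that add atoms: none
Why: The Zn(Cu/Ag) semi-reduction (Boland reduction) delivers hydrogen cis to conjugated triple bonds only, so the diyne should become the (Z,Z)-diene without over-reduction while the isolated terminal alkene stays.

**Step 4**
Reactants: 5 (6Z,8Z)-trideca-6,8,12-trien-1-ol
Product: 6 (5Z,7Z)-13-bromotrideca-1,5,7-triene
Conditions: CBr4, PPh3, CH2Cl2, 0 °C
Reagents that add atoms: carbon tetrabromide, BrC(Br)(Br)Br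
Why: The Appel reaction converts the primary alcohol into the bromide by SN2 under neutral conditions that should not isomerise the diene.

**Step 5**
Reactants: 7 [(2S)-5-oxooxolan-2-yl]methyl 4-methylbenzenesulfonate
Product: 8 methyl 3-[(2S)-oxiran-2-yl]propanoate
Conditions: NaOMe (1.05 equiv), MeOH, 0 °C → rt
Reagents that add atoms: sodium methoxide, C[O-].[Na+]
Why: Methanolysis of the lactone frees the C4 alkoxide, which displaces the neighbouring primary tosylate (intramolecular Williamson etherification); no bond to the stereocentre is broken, so the (S) configuration from L-glutamic acid is kept.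

**Step 6**
Reactants: 6 (5Z,7Z)-13-bromotrideca-1,5,7-triene; 8 methyl 3-[(2S)-oxiran-2-yl]propanoate
Product: 11 (5R)-5-[(7Z,9Z)-tetradeca-7,9,13-trien-1-yl]oxolan-2-one, via Grignard reagent 9 (not isolated), via hydroxy ester 10 (not isolated)
Conditions: Mg, THF, rt; then 8, CuI (10 mol %), THF, −40 → −20 °C; aq. NH4Cl; then TsOH (cat.), CH2Cl2, rt
Reagents that add atoms: none
Why: Copper-catalysed Grignard opening of the terminal epoxide at its CH2 carbon (SN2, faster than ester addition at low temperature) followed by acid-catalysed lactonisation; the C–O bond of the stereocentre is untouched, so its geometry is carried over (the descriptor becomes R only through the priority change).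

**Step 7**
Reactants: 11 (5R)-5-[(7Z,9Z)-tetradeca-7,9,13-trien-1-yl]oxolan-2-one
Product: 12 (5R)-5-[(7Z,9Z)-tetradeca-7,9,13-trien-1-yl]oxolan-2-ol
Conditions: i-Bu2AlH (1.1 equiv), CH2Cl2, −78 °C; aq. potassium sodium tartrate work-up
Reagents that add atoms: none
Why: Partial reduction of the γ-lactone stops at the lactol because the tetrahedral aluminate is stable at −78 °C; the alkenes are inert to the hydride at this temperature.

**Step 8**
Reactants: 13 2-(3-chloropropyl)-1,3-dioxolane
Product: 15 [3-(1,3-dioxolan-2-yl)propyl]triphenylphosphonium iodide, via iodide 14 (not isolated)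
Conditions: NaI (1.1 equiv), PPh3, MeCN, reflux
Reagents that add atoms: triphenylphosphine, c1ccc(cc1)P(c1ccccc1)c1ccccc1; sodium iodide, [Na+].[I-]
Why: Finkelstein halide exchange followed by SN2 quaternisation of triphenylphosphine by the primary iodide; the acetal is stable under these neutral conditions.

**Step 9**
Reactants: 12 (5R)-5-[(7Z,9Z)-tetradeca-7,9,13-trien-1-yl]oxolan-2-ol; 15 [3-(1,3-dioxolan-2-yl)propyl]triphenylphosphonium iodide
Product: 17 (3Z,7R,14Z,16Z)-1-(1,3-dioxolan-2-yl)henicosa-3,14,16,20-tetraen-7-ol, via ylide 16 (not isolated)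
Conditions: 15 (2.3 equiv), KN(SiMe3)2 (2.2 equiv), THF, −78 → 0 °C; then 12, −78 °C → rt
Reagents that add atoms: none
Why: Lithium-free Wittig olefination of the lactol (reacting as its open hydroxy aldehyde) with a non-stabilised ylide goes through the kinetically preferred cis-oxaphosphetane and should give the (Z)-alkene; the carbinol stereocentre is not involved.

**Step 10**
Reactants: 17 (3Z,7R,14Z,16Z)-1-(1,3-dioxolan-2-yl)henicosa-3,14,16,20-tetraen-7-ol
Product: 18 (1R)-3-(1,3-dioxolan-2-yl)-1-{(2S,5R)-5-[(7Z,9Z)-tetradeca-7,9,13-trien-1-yl]oxolan-2-yl}propan-1-ol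
Conditions: Re2O7 (2 equiv), 2,6-lutidine, CH2Cl2, rt; aq. NaHCO3 work-up
Reagents that add atoms: dirhenium heptoxide, O=[Re](=O)(=O)O[Re](=O)(=O)=O
Why: In this hydroxyl-directed oxidative cyclisation with heptavalent rhenium the perrhenate ester of the bishomoallylic alcohol adds its alkoxide oxygen and one oxo oxygen to the same face of the 4,5-alkene (syn addition); this reaction type closes the oxolane 2,5-trans (setting C2' as S from the R carbinol) and, from the Z-alkene, gives the erythro (R) carbinol, and only the alkene placed 4,5 to the free hydroxyl reacts, so the diene and terminal alkene should be spared.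

**Step 11**
Reactants: 18 (1R)-3-(1,3-dioxolan-2-yl)-1-{(2S,5R)-5-[(7Z,9Z)-tetradeca-7,9,13-trien-1-yl]oxolan-2-yl}propan-1-ol
Product: 19 (5R)-5-{(2S,5R)-5-[(7Z,9Z)-tetradeca-7,9,13-trien-1-yl]oxolan-2-yl}oxolan-2-ol
Conditions: 1 M HCl, THF, rt
Reagents that add atoms: water, O
Why: Acid-catalysed acetal hydrolysis frees the aldehyde, which is trapped by the γ-hydroxyl as the five-membered lactol; no stereocentre is touched and the unactivated diene tolerates dilute aqueous acid.

**Step 12**
Reactants: 19 (5R)-5-{(2S,5R)-5-[(7Z,9Z)-tetradeca-7,9,13-trien-1-yl]oxolan-2-yl}oxolan-2-ol; 20 methyl (triphenylphosphoranylidene)acetate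
Product: 21 methyl (2E,6R)-6-hydroxy-6-{(2S,5R)-5-[(7Z,9Z)-tetradeca-7,9,13-trien-1-yl]oxolan-2-yl}hex-2-enoate
Conditions: 20 (1.5 equiv), PhCO2H (cat.), toluene, 40 °C
Reagents that add atoms: none
Why: Wittig olefination of the lactol with the stabilised ylide gives the (E)-enoate through the reversibly formed, more stable trans-oxaphosphetane, and the neutral medium should prevent 5-exo oxa-Michael closure of the free hydroxyl.

**Step 13**
Reactants: 21 methyl (2E,6R)-6-hydroxy-6-{(2S,5R)-5-[(7Z,9Z)-tetradeca-7,9,13-trien-1-yl]oxolan-2-yl}hex-2-enoate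
Product: 23 methyl (2E,6S)-6-hydroperoxy-6-{(2S,5R)-5-[(7Z,9Z)-tetradeca-7,9,13-trien-1-yl]oxolan-2-yl}hex-2-enoate, via triflate 22 (not isolated)
Conditions: Tf2O, 2,6-lutidine, CH2Cl2, −78 °C; then anhydrous H2O2 in Et2O (10 equiv), −78 → 0 °C
Reagents that add atoms: hydrogen peroxide, OO
Why: SN2 displacement of a secondary alkyl triflate by hydrogen peroxide (an alpha-effect nucleophile; the known sulfonate-to-hydroperoxide substitution) should install the hydroperoxide with inversion, turning the erythro (6R) carbinol into the threo (6S) hydroperoxide, while neutral peroxide does not add to the enoate.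

**Step 14**
Reactants: 23 methyl (2E,6S)-6-hydroperoxy-6-{(2S,5R)-5-[(7Z,9Z)-tetradeca-7,9,13-trien-1-yl]oxolan-2-yl}hex-2-enoate
Product: 24 methyl 2-[(3S,6S)-6-{(2S,5R)-5-[(7Z,9Z)-tetradeca-7,9,13-trien-1-yl]oxolan-2-yl}-1,2-dioxan-3-yl]acetate
Conditions: Et2NH (0.3 equiv), CF3CH2OH, rt
Reagents that add atoms: none
Why: Diethylamine reversibly deprotonates the hydroperoxide, its distal oxygen adds to the β-carbon C3 of the (E)-enoate, and trifluoroethanol protonates the ester enolate. The closest known reaction type is the amine-catalysed intramolecular peroxy-Michael addition of hydroperoxy enoates to give 1,2-dioxan-3-ylacetates. The 1,2-dioxane ring closes in the 6-exo-trig mode by forming the O2–C3 bond. The new stereocentre C3 is controlled by C6: in the chair-like transition state the oxolanyl group on C6 and the ester arm on C3 are both equatorial, which gives the 3,6-trans (3S,6S) ring, and because the addition is reversible through the ester enolate the diequatorial trans isomer is also the thermodynamic product. The step needs 6-exo closure at C3 over 7-endo closure at C2 and survival of the O–O bond; the polarised enoate, the absence of any other free nucleophile and a weak base in a protic solvent (which disfavours Kornblum–DeLaMare cleavage) should secure this, and the remote diene and terminal alkene are not electrophilic.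

**Step 15**
Reactants: 24 methyl 2-[(3S,6S)-6-{(2S,5R)-5-[(7Z,9Z)-tetradeca-7,9,13-trien-1-yl]oxolan-2-yl}-1,2-dioxan-3-yl]acetate
Product: 25 2-[(3S,6S)-6-{(2S,5R)-5-[(7Z,9Z)-tetradeca-7,9,13-trien-1-yl]oxolan-2-yl}-1,2-dioxan-3-yl]acetic acid
Conditions: LiOH (3 equiv), THF/H2O 3:1, 0 °C; then 0.5 M HCl to pH 4, 0 °C
Reagents that add atoms: lithium hydroxide, [Li+].[OH-]
Why: Saponification by hydroxide attack at the ester carbonyl is faster at 0 °C than removal of the ester α-proton or of a peroxide C–H, so neither retro-Michael opening nor Kornblum–DeLaMare cleavage should compete and no stereocentre changes.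

**Compound list**

1 | hept-6-yn-1-ol | C#CCCCCCO | starting material
2 | 7-bromohept-6-yn-1-ol | BrC#CCCCCCO | intermediate
3 | hex-1-en-5-yne | C=CCCC#C | starting material
4 | tridec-12-ene-6,8-diyn-1-ol | OCCCCCC#CC#CCCC=C | intermediate
5 | (6Z,8Z)-trideca-6,8,12-trien-1-ol | OCCCCC/C=C\C=C/CCC=C | intermediate
6 | (5Z,7Z)-13-bromotrideca-1,5,7-triene | BrCCCCC/C=C\C=C/CCC=C | intermediate
7 | [(2S)-5-oxooxolan-2-yl]methyl 4-methylbenzenesulfonate | O=C1CC[C@@H](COS(=O)(=O)c2ccc(C)cc2)O1 | starting material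
8 | methyl 3-[(2S)-oxiran-2-yl]propanoate | COC(=O)CC[C@H]1CO1 | intermediate
9 | [(6Z,8Z)-trideca-6,8,12-trien-1-yl]magnesium bromide (not isolated) | Br[Mg]CCCCC/C=C\C=C/CCC=C | intermediate
10 | methyl (4R,11Z,13Z)-4-hydroxyoctadeca-11,13,17-trienoate (not isolated) | COC(=O)CC[C@H](O)CCCCCC/C=C\C=C/CCC=C | intermediate
11 | (5R)-5-[(7Z,9Z)-tetradeca-7,9,13-trien-1-yl]oxolan-2-one | O=C1CC[C@@H](CCCCCC/C=C\C=C/CCC=C)O1 | intermediate
12 | (5R)-5-[(7Z,9Z)-tetradeca-7,9,13-trien-1-yl]oxolan-2-ol (anomer mixture) | OC1CC[C@@H](CCCCCC/C=C\C=C/CCC=C)O1 | intermediate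
13 | 2-(3-chloropropyl)-1,3-dioxolane | ClCCCC1OCCO1 | starting material
14 | 2-(3-iodopropyl)-1,3-dioxolane (not isolated) | ICCCC1OCCO1 | intermediate
15 | [3-(1,3-dioxolan-2-yl)propyl]triphenylphosphonium iodide | [I-].C1COC(CCC[P+](c2ccccc2)(c2ccccc2)c2ccccc2)O1 | intermediate
16 | [3-(1,3-dioxolan-2-yl)propylidene]triphenylphosphorane (not isolated) | C1COC(CCC=P(c2ccccc2)(c2ccccc2)c2ccccc2)O1 | intermediate
17 | (3Z,7R,14Z,16Z)-1-(1,3-dioxolan-2-yl)henicosa-3,14,16,20-tetraen-7-ol | O[C@H](CCCCCC/C=C\C=C/CCC=C)CC/C=C\CCC1OCCO1 | intermediate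
18 | (1R)-3-(1,3-dioxolan-2-yl)-1-{(2S,5R)-5-[(7Z,9Z)-tetradeca-7,9,13-trien-1-yl]oxolan-2-yl}propan-1-ol | C=CCC/C=C\C=C/CCCCCC[C@@H]1CC[C@@H]([C@H](O)CCC2OCCO2)O1 | intermediate
19 | (5R)-5-{(2S,5R)-5-[(7Z,9Z)-tetradeca-7,9,13-trien-1-yl]oxolan-2-yl}oxolan-2-ol (anomer mixture) | C=CCC/C=C\C=C/CCCCCC[C@@H]1CC[C@@H]([C@H]2CCC(O)O2)O1 | intermediate
20 | methyl (triphenylphosphoranylidene)acetate | COC(=O)C=P(c1ccccc1)(c1ccccc1)c1ccccc1 | starting material
21 | methyl (2E,6R)-6-hydroxy-6-{(2S,5R)-5-[(7Z,9Z)-tetradeca-7,9,13-trien-1-yl]oxolan-2-yl}hex-2-enoate | C=CCC/C=C\C=C/CCCCCC[C@@H]1CC[C@@H]([C@H](O)CC/C=C/C(=O)OC)O1 | intermediate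
22 | methyl (2E,6R)-6-{(2S,5R)-5-[(7Z,9Z)-tetradeca-7,9,13-trien-1-yl]oxolan-2-yl}-6-[(trifluoromethanesulfonyl)oxy]hex-2-enoate (not isolated) | C=CCC/C=C\C=C/CCCCCC[C@@H]1CC[C@@H]([C@H](OS(=O)(=O)C(F)(F)F)CC/C=C/C(=O)OC)O1 | intermediate
23 | methyl (2E,6S)-6-hydroperoxy-6-{(2S,5R)-5-[(7Z,9Z)-tetradeca-7,9,13-trien-1-yl]oxolan-2-yl}hex-2-enoate | C=CCC/C=C\C=C/CCCCCC[C@@H]1CC[C@@H]([C@@H](OO)CC/C=C/C(=O)OC)O1 | intermediate
24 | methyl 2-[(3S,6S)-6-{(2S,5R)-5-[(7Z,9Z)-tetradeca-7,9,13-trien-1-yl]oxolan-2-yl}-1,2-dioxan-3-yl]acetate | C=CCC/C=C\C=C/CCCCCC[C@@H]1CC[C@@H]([C@@H]2CC[C@@H](CC(=O)OC)OO2)O1 | intermediate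
25 | 2-[(3S,6S)-6-{(2S,5R)-5-[(7Z,9Z)-tetradeca-7,9,13-trien-1-yl]oxolan-2-yl}-1,2-dioxan-3-yl]acetic acid | C=CCC/C=C\C=C/CCCCCC[C@@H]1CC[C@@H]([C@@H]2CC[C@@H](CC(=O)O)OO2)O1 | target

**Total step count:** 15
**Longest linear sequence:** 13 steps (steps 1, 2, 3, 4, 6, 7, 9, 10, 11, 12, 13, 14, 15)

**Steps most likely to fail**

Step 13. The displacement at the hindered secondary centre next to the oxolane oxygen may be outrun by elimination, or by participation of the ring oxygen leading to ring expansion and loss of stereochemical integrity. Fallback: starting from 21, the triflate 22 would be generated as before and treated with an anionic, masked peroxide nucleophile, 2-methoxypropan-2-yl hydroperoxide with CsOH·H2O in DMF at 0 °C. This direct SN2 reaction with a charged nucleophile should give, with inversion, the peroxyketal methyl (2E,6S)-6-[(2-methoxypropan-2-yl)peroxy]-6-{(2S,5R)-5-[(7Z,9Z)-tetradeca-7,9,13-trien-1-yl]oxolan-2-yl}hex-2-enoate F1. Mild hydrolysis of the peroxyketal (AcOH/H2O/THF, rt) would release the hydroperoxide and return to the route at 23.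

Step 10. The rhenium reagent may oxidise or isomerise the remote (Z,Z)-diene, may cleave the acetal, or the perrhenate ester may cyclise sluggishly. Fallback: the oxolane would be built from a diepoxide before any diene is present.
- Setting out from 8, reduction with i-Bu2AlH at −78 °C would give 3-[(2S)-oxiran-2-yl]propanal F2.
- In parallel, 13 would be S-alkylated with 1-phenyl-1H-tetrazole-5-thiol (K2CO3, DMF) to 5-{[3-(1,3-dioxolan-2-yl)propyl]sulfanyl}-1-phenyl-1H-tetrazole F3 and oxidised (mCPBA, NaHCO3) to 5-{[3-(1,3-dioxolan-2-yl)propyl]sulfonyl}-1-phenyl-1H-tetrazole F4.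
- Julia–Kocienski olefination of F2 with F4 (KN(SiMe3)2, DME, −60 °C) should give the E-alkene 2-{(3E)-6-[(2S)-oxiran-2-yl]hex-3-en-1-yl}-1,3-dioxolane F5.
- Shi epoxidation (D-fructose-derived ketone, KHSO5, pH 10.5) would give the diepoxide 2-(2-{(2R,3R)-3-[2-((2S)-oxiran-2-yl)ethyl]oxiran-2-yl}ethyl)-1,3-dioxolane F6.
- CuI-catalysed opening of the terminal epoxide by Grignard reagent 9 would give the epoxy alcohol (1R)-1-{(2R,3R)-3-[2-(1,3-dioxolan-2-yl)ethyl]oxiran-2-yl}heptadeca-10,12,16-trien-3-ol-type compound, named (3R,10Z,12Z)-1-{(2R,3R)-3-[2-(1,3-dioxolan-2-yl)ethyl]oxiran-2-yl}heptadeca-10,12,16-trien-3-ol F7.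
- With camphorsulfonic acid (cat., CH2Cl2, 0 °C) F7 should close 5-exo at the proximal epoxide carbon with inversion, returning to the route at 18.

Step 14. The ring closure may show poor facial selectivity at C3 if equilibration is incomplete, or the base may cleave the peroxide before the trans isomer accumulates.

**Further compounds**

F1 | step 13 | methyl (2E,6S)-6-[(2-methoxypropan-2-yl)peroxy]-6-{(2S,5R)-5-[(7Z,9Z)-tetradeca-7,9,13-trien-1-yl]oxolan-2-yl}hex-2-enoate | C=CCC/C=C\C=C/CCCCCC[C@@H]1CC[C@@H]([C@@H](OOC(C)(C)OC)CC/C=C/C(=O)OC)O1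
F2 | step 10 | 3-[(2S)-oxiran-2-yl]propanal | O=CCC[C@H]1CO1
F3 | step 10 | 5-{[3-(1,3-dioxolan-2-yl)propyl]sulfanyl}-1-phenyl-1H-tetrazole | C1COC(CCCSc2nnnn2-c2ccccc2)O1
F4 | step 10 | 5-{[3-(1,3-dioxolan-2-yl)propyl]sulfonyl}-1-phenyl-1H-tetrazole | O=S(=O)(CCCC1OCCO1)c1nnnn1-c1ccccc1
F5 | step 10 | 2-{(3E)-6-[(2S)-oxiran-2-yl]hex-3-en-1-yl}-1,3-dioxolane | C1COC(CC/C=C/CC[C@H]2CO2)O1
F6 | step 10 | 2-(2-{(2R,3R)-3-[2-((2S)-oxiran-2-yl)ethyl]oxiran-2-yl}ethyl)-1,3-dioxolane | C1COC(CC[C@H]2O[C@@H]2CC[C@H]3CO3)O1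
F7 | step 10 | (3R,10Z,12Z)-1-{(2R,3R)-3-[2-(1,3-dioxolan-2-yl)ethyl]oxiran-2-yl}heptadeca-10,12,16-trien-3-ol | C=CCC/C=C\C=C/CCCCCC[C@@H](O)CC[C@H]1O[C@@H]1CCC2OCCO2
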